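The readings stem from a simulated flask with constants of no real substance; noise was put on by code.

The ratio of target at 10.0 h to target at 8.00 h in Sunday's run, 0.958, was what I reckoned from.

| flask | substrate | remark | time |
|---|---|---|---|
| Sunday's | 0.44 M | run made earlier |  |
| ash | 0.80 M |  | 4.0 h |
| maple | 0.40 M |  | 15 h |

Sunday's run (percent of the substrate charged)

| time / h | target / % |
|---|---|
| 2.00 | 45.3 |
| 4.00 | 62.9 |
| 5.00 | 67.2 |
| 8.00 | 71.6 |
| 10.0 | 68.6 |

(each reading ± 0.5 percentage points)

- the flask that ends with the higher amount of target, in percent of the substrate charged, or "neither" when 2 percentage points or less lies between them (ash / maple / neither)
- final target, as a percentage of the substrate charged, in ash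
- final target, as a percentage of the substrate charged, in maple

- on the list of suspects stand: substrate -> side product; target <-> isomer of the product; substrate -> target

1. I kept a ledger on the substrate, the limiting reagent, in percent of the charge. Its suspected exits were target, side product and, through target, isomer of the product.

2. In Sunday's run the target entry stood at 71.6% at 8.00 h and 68.6% at 10.0 h, so the other entries together, substrate still left included, went from 28.4% to 31.4%.

3. As I read Sunday's run, control changed hands near its highest reading: the making of target led before it, and the loss of target led after it. I named the tail rate, λ = 0.0214 h⁻¹, the net fractional fall of target per hour past that crossing. It is a reading and carries the scatter.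

4. One charge could not test the orders, so I assumed first-order steps, which carry percent curves across charges. Ash, read earlier than the crossing, took Sunday's 62.9% at 4.00 h.

5. Maple, read later than the crossing, took the tail from Sunday's last reading and came to 61.6%.

6. My books closed with a gap of 1.3 percentage points, smaller than the margin of 2 points, so I said neither.

7. The forecast parted from me: it gave 65% for ash and 60% for maple and chose ash, in the words “Ash is therefore likely ahead by a few points”.

The flasks gave 63.3% in ash and 63.7% in maple, which counts as neither.

    substrate → side product (k = 0.00120 min⁻¹)
    target ⇌ isomer of the product (K = 3.00, k = 3.60 × 10⁻⁴ min⁻¹)
    substrate → target (k = 0.00570 min⁻¹)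

In maple, the conversion of substrate into target had 96% of its turnover up to 15.0 h behind it by 7.50 h, with substrate down to 4.48%. The conversion of target into isomer of the product had 45% of its turnover behind it then and ran on, and maple held 18.7% of isomer of the product at 15.0 h. λ had put maple 2.1 points low. For maple left until 2.5 d, λ gives 23.5%; that flask held 32.5% of target and 50.1% of isomer of the product.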